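West and north, two earlier runs with equal partner and protic impurity but substrate at 0.034 M and 0.17 M, stood level at 1.00 h, with 10.7 % and 10.5 % of target. By 5.00 h they had parted, at 75.7 % and 49.8 %.

| flask | substrate | partner | protic impurity | remark | time |
|---|---|---|---|---|---|
| west | 0.034 M | 0.26 M | 0.060 M | run made earlier |  |
| north | 0.17 M | 0.26 M | 0.060 M | run made earlier |  |
| north-west | 0.20 M | 0.29 M | 0.060 M | run made earlier |  |
| dusk | 0.060 M | 0.200 M | 0.0600 M |  | 5.0 h |
| noon | 0.20 M | 0.260 M | 0.0600 M |  | 5.0 h |

| run | time / h | target / % | substrate / % |
|---|---|---|---|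
| west | 0.333 | 0.7 | 63.1 |
| west | 1.00 | 10.7 | 25.5 |
| west | 2.00 | 35.5 | 4.9 |
| west | 2.50 | 47.4 | 4.3 |
| west | 4.00 | 68.1 | 0.1 |
| west | 5.00 | 75.7 | 0 |
| north | 0.417 | 0.8 | 56.9 |
| north | 0.667 | 2.9 | 41.8 |
| north | 1.00 | 10.5 | 24.4 |
| north | 2.00 | 27.7 | 5.0 |
| north | 3.00 | 39.5 | 0.9 |
| north | 5.00 | 49.8 | 0.8 |
| north-west | 0.417 | 1.3 | 54.8 |
| north-west | 1.33 | 18.3 | 16.4 |
| north-west | 2.50 | 34.1 | 3.4 |
| north-west | 4.00 | 48.2 | 0.1 |
| north-west | 5.00 | 51.1 | 0 |

(standard deviation of a reading: 1 percentage point)



- which of the two ends with the higher amount of target, in percent of the substrate charged ("neither" if they lie within 2 percentage points) (dusk / noon / neither)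
- target at the end, in percent of the substrate charged, dusk
- target at the end, in percent of the substrate charged, noon

Two chemists argue over these runs. The first looks at the level pair: substrate in those runs stood at 25.5 % and 24.4 % at 1.00 h, so she treats percent of target as independent of loading, and expects dusk and noon to finish together, the answer "neither".

The second points to the later readings and writes a balance of partner. From the partner charged she takes what the protic impurity could consume, and divides by the substrate it has to serve: the spare partner ratio, ([partner] − [protic impurity]) / [substrate] at the charge, which for noon is 1.00. West has 5.88 and ended at 75.7 %; north has 1.18 and ended at 49.8 %; north-west has 1.15 and ended at 51.1 %. Dusk, at 2.33, lies above north and below west, while noon lies just under north, so she reads dusk well above noon.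

The forecast is hers: dusk ends higher, with 62 % for dusk and 45 % for noon. Its ground is this: “Yield then depends on loading”.

Dusk gives 59.4 % and noon 47.2 %, so dusk ends higher, by 12 percentage points, and the forecast holds. The first chemist keeps the substrate itself: at 2.50 h dusk and noon both hold 3.17 % of it.

    open intermediate + second intermediate → target (k = 0.0390 M⁻¹ min⁻¹)
    2 open intermediate → homo product (k = 0.0320 M⁻¹ min⁻¹)
    partner + protic impurity → quenched reagent (k = 0.0910 M⁻¹ min⁻¹)
    partner → second intermediate (k = 0.0190 min⁻¹)
    substrate → open intermediate (k = 0.0230 min⁻¹)

At the end of dusk, the step to target uses open intermediate 7.0 times as fast as the pairing to homo product, the selectivity factor of that moment, and 19.0 % still stands as open intermediate, with a half-life by that step of 2.3 h. Left until 50.0 h, dusk reaches 77.2 % and noon 57.0 %, the same order.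

A neighbour of dusk charged with 0.12 M of partner has a ratio of 1.00, level with noon's 1.00, which places it near noon's 47.2 %. It ends at 41.2 %, lower by 6 points, with 29.8 % still open intermediate.

Readings and results are simulated from invented constants; the scatter is artificial.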